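A small charge of free catalyst, 10.0% of the substrate in teal, green and amber, has to go round 10.0 times to turn the substrate into product, so this reckoning follows one catalyst and counts its rounds.

common to all: substrate 0.84 M; coupling partner 1.26 M
- Saturday's: free catalyst 56 mM; temperature 8 °C; run made earlier
- Thursday's: free catalyst 130 mM; temperature 24 °C; run made earlier
- teal: free catalyst 84 mM; temperature 0 °C; time 20 min
- green: free catalyst 84 mM; temperature 15 °C; time 20 min
- amber: free catalyst 84 mM; temperature 30 °C; time 20 min

| run | time / min | catalyst intermediate E / % | product / % | substrate / % | catalyst intermediate C / % |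
|---|---|---|---|---|---|
| Saturday's | 2.50 | 0.8 | 4.5 | 93.3 | 0.5 |
| Saturday's | 5.00 | 0.1 | 9.8 | 88.9 | 0.5 |
| Saturday's | 6.00 | 0.1 | 12.3 | 86.7 | 0.9 |
| Saturday's | 10.0 | 1.2 | 20.7 | 78.3 | 1.4 |
| Saturday's | 12.0 | 0.1 | 24.5 | 74.5 | 0 |
| Saturday's | 15.0 | 1.0 | 30.4 | 67.6 | 0.7 |
| Thursday's | 0.250 | 0 | 0.9 | 98.3 | 0.4 |
| Thursday's | 0.833 | 1.0 | 6.2 | 91.6 | 0 |
| Thursday's | 1.50 | 0.7 | 13.2 | 85.7 | 0.4 |
| Thursday's | 2.00 | 0 | 18.8 | 80.4 | 0.5 |
| Thursday's | 3.00 | 0.6 | 27.9 | 71.1 | 0 |
| Thursday's | 4.00 | 0 | 36.3 | 63.0 | 0 |
| Thursday's | 5.00 | 0.6 | 43.5 | 56.3 | 0 |

(readings scatter by 0.5 percentage points)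

* which of these there is most of at the end, counted by the substrate in it, teal (catalyst intermediate E / catalyst intermediate C / substrate / product)
* which of these there is most of at the end, counted by the substrate in it, green (catalyst intermediate E / catalyst intermediate C / substrate / product)
* which of these there is most of at the end, counted by the substrate in it, amber (catalyst intermediate E / catalyst intermediate C / substrate / product)
* the largest of these amounts at the end, in percent of the substrate charged, teal
* the largest of these amounts at the end, in percent of the substrate charged, green
* the largest of these amounts at the end, in percent of the substrate charged, amber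

The first rung is the catalyst forms that can be read. In Saturday's run, catalyst intermediates C and E read 1.4% and 1.2% at 10.0 min, with a scatter of 0.5 percentage points, against a catalyst charge of 6.67% of the substrate. Substrate and product together still read 98.0% at 15.0 min, so this reckoning follows the substrate through these two.

The next rung is the round. Substrate falls on a pseudo-first-order line, with 0.0258 /min in Saturday's run and 0.117 /min in Thursday's, from first reading to last. Catalyst charge over the starting loss of substrate gives the round time, the minutes one catalyst needs per substrate at full charge: 2.59 min at 8 °C and 1.32 min at 24 °C. This assumes first order in catalyst, since the two runs changed catalyst and temperature together. The round time is then carried geometrically along the temperature.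

The last rung is the halving. Loss keeps step with the substrate present, so half is gone after the halving count, the natural logarithm of two times the substrate-to-catalyst charge ratio, counted in rounds at the starting pace: 6.93.

| Flask | Round time | Rounds in the run | Substrate left |
|---|---|---|---|
| teal | 3.62 min | 5.52 | 57.6% |
| green | 1.93 min | 10.4 | 35.4% |
| amber | 1.02 min | 19.5 | 14.2% |

By this reckoning teal makes fewer rounds than the count, while green and amber make more. This reckoning therefore has substrate leading in teal, and product leading at 64.6% in green and 85.8% in amber.

The forecast, which takes off a lag and warns that “Temperature and catalyst changed together, so they cannot be separated.”, gives substrate at 60% in teal, product at 64% in green and product at 85% in amber.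

Teal ends with substrate at 63.6%, green with product at 67.9% and amber with product at 85.5%.

    coupling partner + free catalyst → catalyst intermediate A (k = 0.0270 /M/s, Ea = 44.0 kJ/mol)
    catalyst intermediate A ⇌ catalyst intermediate B (K = 2.70, k = 0.0160 /s, Ea = 70.0 kJ/mol, ΔH = −4.00 kJ/mol)
    substrate + catalyst intermediate B ⇌ catalyst intermediate C (K = 0.620 /M, k = 0.0420 /M/s, Ea = 37.0 kJ/mol, ΔH = −67.0 kJ/mol)
    catalyst intermediate C → released group + catalyst intermediate D (k = 0.0330 /s, Ea = 80.0 kJ/mol)
    catalyst intermediate D → catalyst intermediate E (k = 0.0670 /s, Ea = 79.0 kJ/mol)
    catalyst intermediate E → free catalyst + product (k = 0.0320 /s, Ea = 67.0 kJ/mol)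
    (constants at 0 °C)

Taken as it stands at 20.0 min, green has a slowest mode with a half-life of 12.5 min, shorter than the 20 min of the run. That is 1.60 half-lives, while the 10.4 reckoned rounds over the count of 6.93 make 1.50 halvings, and green's substrate ends at 31.6%. Green run at −10 °C has a round time of 5.52 min by the same rule, so 3.63 rounds, fewer than the count, and that flask ends with substrate leading at 83.3%.

Readings and results come from a simulation for substances that don't exist; the scatter is artificial.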